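**Retrosynthetic overview**
1. The C1–OH bond is made last, by radical Markovnikov hydration of a C1=C2 alkene. Oxygen enters anti to the ring A bromine; this is the key C–O bond.
2. The ring A Br/Cl pair comes from a reagent-controlled epoxide. Its C–O bonds carry the facial information and are exchanged for Br and Cl in one flask (new step), while C1 is still sp2.
3. C3'–Br comes by inversion of a C3'–OH set by conjugate borylation/oxidation. C5'–OH comes from an enone carbonyl installed by allylic C–H oxidation.
4. Ring A is the only ring built, by a cobalt-catalysed [4+2] of a quaternary terminal alkyne with isoprene.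
5. The cyclopentane and the C1' quaternary centre are bought as (+)-camphoric acid. The C3' carboxyl becomes the alkene and the C1' carboxyl becomes the alkyne.

**Locants used.** Cyclopentane: C1' (quaternary, bears CH3 and ring A), C2' (CMe2), C3' (Br), C4', C5' (OH). Ring A: C1 (bonded to C1'), C2, C3, C4 (CH3, Cl), C5 (Br), C6.

**Assumption.** The SMILES is read as (1'S,3'S,5'R,1R,4S,5S). On the cyclopentane, Br, OH and ring A are all cis. On ring A, OH is cis to Cl and trans to Br.

**Step 1**
Reactants: 1 (1R,3S)-(+)-camphoric acid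
Product: 2 dimethyl (1R,3S)-camphorate
Conditions: MeI, K2CO3, DMF, rt
Reagents that add atoms: iodomethane, CI
Why: Carboxylate O-alkylation (SN2 on MeI) esterifies both acids, including the hindered tertiary one, and touches no stereocentre.

**Step 2**
Reactants: 2 dimethyl (1R,3S)-camphorate
Product: 3 (1R,3S)-camphoric acid 1-methyl ester (free CO2H on C3')
Conditions: KOH (1.05 equiv), MeOH/H2O, rt; then aq. HCl
Reagents that add atoms: potassium hydroxide, [K+].[OH-]
Why: Chemoselective saponification cleaves only the secondary C3' ester because the ester on quaternary C1' is shielded like a pivalate, and any epimerisation at C3' is harmless since C3' becomes sp2 next.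

**Step 3**
Reactants: 3 (1R,3S)-camphoric acid 1-methyl ester
Product: 4 methyl (1R)-1,2,2-trimethylcyclopent-3-ene-1-carboxylate
Conditions: [Ir(dF(CF3)ppy)2(dtbbpy)]PF6 (1 mol %), Co(dmgH)2(py)Cl (5 mol %), Cs2CO3 (0.2 equiv), DME/H2O, blue LED, rt
Reagents that add atoms: none
Why: In this photoredox/cobaloxime dehydrogenative decarboxylative olefination the C3' radical has β-hydrogens only on C4', so a single alkene C3'=C4' forms and C1' is untouched.

**Step 4**
Reactants: 4 methyl (1R)-1,2,2-trimethylcyclopent-3-ene-1-carboxylate; 5 dimethyl (1-diazo-2-oxopropyl)phosphonate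
Product: 7 (4S)-4-ethynyl-3,3,4-trimethylcyclopent-1-ene, via aldehyde 6 (not isolated)
Conditions: iBu2AlH, CH2Cl2, −78 °C; then MeOH, K2CO3, 5, −78 °C to rt (product volatile, kept in solution)
Reagents that add atoms: dimethyl (1-diazo-2-oxopropyl)phosphonate (5), CC(=O)C(=[N+]=[N-])P(=O)(OC)OC
Why: Partial ester reduction is followed in the same flask by Ohira–Bestmann (Seyferth–Gilbert) homologation, and the quaternary C1' cannot epimerise.

**Step 5**
Reactants: 7 (4S)-4-ethynyl-3,3,4-trimethylcyclopent-1-ene
Product: 9 (5S)-5-ethynyl-4,4,5-trimethylcyclopent-2-en-1-one, via allylic alcohol 8 (not isolated)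
Conditions: SeO2 (0.3 equiv), t-BuOOH, CH2Cl2, rt to 40 °C; crude alcohol, Dess–Martin periodinane, NaHCO3, CH2Cl2
Reagents that add atoms: tert-butyl hydroperoxide, CC(C)(C)OO
Why: The SeO2 allylic hydroxylation (ene reaction, then [2,3]-shift) can take hydrogen only from C5' and returns oxygen to C5', so the C5'–O bond forms regiospecifically, and the oxidation to the enone makes the carbinol configuration irrelevant.

**Step 6**
Reactants: 9 (5S)-5-ethynyl-4,4,5-trimethylcyclopent-2-en-1-one; 10 isoprene
Product: 11 (5R)-4,4,5-trimethyl-5-(4-methylcyclohexa-1,4-dien-1-yl)cyclopent-2-en-1-one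
Conditions: CoBr2(dppe) (10 mol %), Zn, ZnI2, CH2Cl2, rt
Reagents that add atoms: isoprene (10), CC(=C)C=C
Why: The cobalt-catalysed neutral Diels–Alder reaction of a terminal alkyne with isoprene gives the 1,4-("para") cyclohexadiene with the dppe ligand, which builds ring A with C1 still sp2 and creates no stereocentre.

**Step 7**
Reactants: 11 (5R)-4,4,5-trimethyl-5-(4-methylcyclohexa-1,4-dien-1-yl)cyclopent-2-en-1-one
Product: 14 (1'S,3'R,5'R)-diol (C3'-OH trans to ring A; C5'-OH cis to ring A), via boryl ketone 12 (not isolated), via boryl alcohol 13 (not isolated)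
Conditions: CuCl (5 mol %), DPEphos, NaOtBu (10 mol %), B2pin2, MeOH (2 equiv), THF, rt; then NaBH4, MeOH, −40 °C; then NaBO3·4H2O, THF/H2O, rt
Reagents that add atoms: sodium perborate, [Na+].[Na+].O[B-]1(O)OO[B-](O)(O)OO1
Why: Copper-catalysed conjugate borylation delivers Bpin to C3' on the face anti to ring A (syn to the C1' methyl), borohydride attacks C5'=O from that same open face so that OH ends cis to ring A, and the perborate oxidation of C–B is stereoretentive.

**Step 8**
Reactants: 14 (1'S,3'R,5'R)-diol
Product: 15 (1R,2S,4S)-4-bromo-2,3,3-trimethyl-2-(4-methylcyclohexa-1,4-dien-1-yl)cyclopentan-1-ol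
Conditions: CBr4, PPh3, 2,6-lutidine, toluene, 0 to 60 °C
Reagents that add atoms: tetrabromomethane, BrC(Br)(Br)Br
Why: In this Appel reaction the C3'-OH is activated in preference to the C5'-OH, which is buried between quaternary C1' and ring A, and SN2 inversion places Br cis to ring A (3'S).

**Step 9**
Reactants: 15 bromo alcohol diene
Product: 16 (4S,5R)-4,5-epoxide of 15 (oxygen on the face that will carry Cl; C1=C2 retained)
Conditions: 1,2:4,5-di-O-isopropylidene-β-D-erythro-hexo-2,3-diulo-2,6-pyranose (30 mol %), KHSO5 (as 2KHSO5·KHSO4·K2SO4), K2CO3, Bu4NHSO4, MeCN/CH2(OMe)2/aq. Na2B4O7 buffer, 0 °C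
Reagents that add atoms: potassium peroxymonosulfate, [K+].[O-]S(=O)(=O)OO
Why: In the Shi asymmetric epoxidation the chiral dioxirane takes the less hindered methyl-bearing alkene, and the D-fructose-derived catalyst fixes the face in the sense known for 1-substituted cyclohexenes, so C4 and C5 are set by the reagent and not by the remote cyclopentane.

**Step 10**
Reactants: 16 epoxide
Product: 18 (1'S,3'S,5'R,4S,5S)-alkene bromochloride (C4-Cl, C5-Br trans; C1=C2 retained), via bromohydrin borate 17 (not isolated)
Conditions: BCl3 (2.5 equiv), Bu4NBr (1.05 equiv), 2,6-di-tert-butyl-4-methylpyridine, CH2Cl2, −78 to −10 °C; aq. NaHCO3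
Reagents that add atoms: tetrabutylammonium bromide, CCCC[N+](CCCC)(CCCC)CCCC.[Br-]; boron trichloride, ClB(Cl)Cl
Why: Proposed new method: a one-flask deoxygenative bromochlorination of an epoxide in which the oxygen face is handed on to chlorine; BCl3 and Bu4NBr pair up as Bu4N[BCl3Br], which holds chloride on boron and offers bromide as the only transferable halide, so the BCl3-activated oxirane is first opened anti by bromide (at C5 or at C4, both anti); on warming, excess BCl3 turns the dichloroboryl ether into a leaving group, the anti bromine expels it, and both regioisomeric bromohydrins funnel into the same bromonium ion on the face opposite the former oxygen; chloride now released from boron opens this ion at tertiary C4 from the face oxygen has left, as a normal trans-diaxial opening because C1 is still sp2 and ring A is not conformationally locked; the outcome is Cl with retention at C4 and Br with inversion at C5, the hindered pyridine traps the HCl formed from the free C5'-OH, and that borate is hydrolysed on work-up; the closest known reaction types are BCl3/Bu4NI ether cleavage, deoxydihalogenation of epoxides by halophosphonium salts, and retentive substitution of β-bromo alcohols through bromonium ions.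

**Step 11**
Reactants: 18 alkene bromochloride
Product: 20 target (1'S,3'S,5'R,1R,4S,5S), via hydroperoxide 19 (not isolated)
Conditions: Mn(dpm)3 (15 mol %), PhSiH3, O2 (1 atm), iPrOH/CH2Cl2, 0 °C; then PPh3
Reagents that add atoms: dioxygen, O=O
Why: In the Mukaiyama hydration (metal-hydride hydrogen atom transfer) H adds to C2, and the tertiary C1 radical takes O2 on the face anti to the C5 bromine because the other face is 1,3-syn-axial to Br, which gives axial OH with equatorial cyclopentyl, Br and Cl (1R), while PPh3 reduces the hydroperoxide heterolytically and so avoids an alkoxyl radical that would fragment.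

**Compound list**
1 | (1R,3S)-(+)-camphoric acid | CC1(C)[C@@H](C(=O)O)CC[C@@]1(C)C(=O)O | starting material
2 | dimethyl (1R,3S)-camphorate | CC1(C)[C@@H](C(=O)OC)CC[C@@]1(C)C(=O)OC | intermediate
3 | (1R,3S)-camphoric acid 1-methyl ester | CC1(C)[C@@H](C(=O)O)CC[C@@]1(C)C(=O)OC | intermediate
4 | methyl (1R)-1,2,2-trimethylcyclopent-3-ene-1-carboxylate | CC1(C)C=CC[C@@]1(C)C(=O)OC | intermediate
5 | dimethyl (1-diazo-2-oxopropyl)phosphonate | CC(=O)C(=[N+]=[N-])P(=O)(OC)OC | starting material
6 | (1R)-1,2,2-trimethylcyclopent-3-ene-1-carbaldehyde | CC1(C)C=CC[C@@]1(C)C=O | intermediate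
7 | (4S)-4-ethynyl-3,3,4-trimethylcyclopent-1-ene | CC1(C)C=CC[C@@]1(C)C#C | intermediate
8 | (5S)-5-ethynyl-4,4,5-trimethylcyclopent-2-en-1-ol (either carbinol epimer) | CC1(C)C=CC(O)[C@@]1(C)C#C | intermediate
9 | (5S)-5-ethynyl-4,4,5-trimethylcyclopent-2-en-1-one | CC1(C)C=CC(=O)[C@@]1(C)C#C | intermediate
10 | isoprene | CC(=C)C=C | starting material
11 | (5R)-4,4,5-trimethyl-5-(4-methylcyclohexa-1,4-dien-1-yl)cyclopent-2-en-1-one | CC1(C)C=CC(=O)[C@@]1(C)C1=CCC(C)=CC1 | intermediate
12 | (1'R,3'R)-β-boryl ketone (Bpin on C3' trans to ring A) | CC1(C)[C@H](B2OC(C)(C)C(C)(C)O2)CC(=O)[C@@]1(C)C1=CCC(C)=CC1 | intermediate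
13 | (1'R,3'R,5'R)-boryl alcohol | CC1(C)[C@H](B2OC(C)(C)C(C)(C)O2)C[C@@H](O)[C@@]1(C)C1=CCC(C)=CC1 | intermediate
14 | (1'S,3'R,5'R)-diol | CC1(C)[C@H](O)C[C@@H](O)[C@@]1(C)C1=CCC(C)=CC1 | intermediate
15 | (1R,2S,4S)-4-bromo-2,3,3-trimethyl-2-(4-methylcyclohexa-1,4-dien-1-yl)cyclopentan-1-ol | CC1(C)[C@@H](Br)C[C@@H](O)[C@@]1(C)C1=CCC(C)=CC1 | intermediate
16 | (4S,5R)-4,5-epoxide of 15 | CC1(C)[C@@H](Br)C[C@@H](O)[C@@]1(C)C1=CC[C@]2(C)O[C@@H]2C1 | intermediate
17 | C4-O,C5'-O-bis(dichloroboryl) ether of the (4S,5S)-bromohydrin | CC1(C)[C@@H](Br)C[C@@H](OB(Cl)Cl)[C@@]1(C)C1=CC[C@](C)(OB(Cl)Cl)[C@@H](Br)C1 | intermediate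
18 | (1'S,3'S,5'R,4S,5S)-alkene bromochloride | CC1(C)[C@@H](Br)C[C@@H](O)[C@@]1(C)C1=CC[C@](C)(Cl)[C@@H](Br)C1 | intermediate
19 | (1R)-C1 hydroperoxide | CC1(C)[C@@H](Br)C[C@@H](O)[C@@]1(C)[C@@]1(OO)CC[C@](C)(Cl)[C@@H](Br)C1 | intermediate
20 | CNP0158757.1 | CC1(C)[C@@H](Br)C[C@@H](O)[C@@]1(C)[C@@]1(O)CC[C@](C)(Cl)[C@@H](Br)C1 | target

**Total step count:** 11. **Longest linear sequence:** 11.

**Three steps most likely to fail**

**Step 8 (Appel inversion at C3').** The backside of C3' is neopentylic and lies on the face that carries ring A. Elimination to the C3'=C4' alkene or a methyl shift may therefore win. The fallback sets out from 13, obtained by stopping step 7 before the perborate oxidation. Treatment with 3,5-bis(trifluoromethyl)phenyllithium (2.1 equiv, THF, −78 °C) gives the dilithium boronate complex F1. N-Bromosuccinimide then brominates F1 with inversion at carbon (electrophilic substitution of a boronate complex). This replaces nucleophilic attack on a carbinol derivative by electrophilic attack on a C–B bond and returns to the route at 15.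

**Step 10 (the proposed new step).** The oxirane may undergo hydride shift to a ketone, be opened by chloride first, or lose a proton after ionisation. The fallback uses known chemistry and sets out from 15, leaving out steps 9 and 10. Anti addition of Bu4NBrCl2 (CH2Cl2, −78 °C) occurs at the less hindered C4=C5 alkene and gives 18 directly. It forms together with its ring A diastereomer, the (4R,5R)-bromochloride F2, because the cyclopentane is too remote to bias the face. The two are separated by chromatography. F2 is returned to 15 with Zn in AcOH/THF and resubmitted. The route is rejoined at 18.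

**Step 11 (hydration of the hindered alkene).** Hydrogen atom transfer may be slow next to the tert-alkyl group. Any O–O homolysis would cleave the C1–C1' bond, and O2 is a poorly selective trap. The fallback sets out from 18 and replaces the radical by an ionic anti addition. Hg(OCOCF3)2 in THF/H2O gives the trans-diaxial hydroxymercurial F3, with OH axial on C1 and Hg on C2. The opposite diaxial mode would place OH syn-axial to Br and Hg syn-axial to Cl. NaBH4 in aq. NaOH at 0 °C then removes mercury and gives 20.

**Further compounds**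
F1 | step 8 | dilithium boronate complex of 13 with the 3,5-bis(trifluoromethyl)phenyl group on boron | [Li+].[Li+].CC1(C)[C@H]([B-]2(OC(C)(C)C(C)(C)O2)c2cc(cc(c2)C(F)(F)F)C(F)(F)F)C[C@@H]([O-])[C@@]1(C)C1=CCC(C)=CC1
F2 | step 10 | (1'S,3'S,5'R,4R,5R)-alkene bromochloride | CC1(C)[C@@H](Br)C[C@@H](O)[C@@]1(C)C1=CC[C@@](C)(Cl)[C@H](Br)C1
F3 | step 11 | C2-(trifluoroacetoxymercurio) derivative of 20 (Hg trans to the C1 hydroxyl) | CC1(C)[C@@H](Br)C[C@@H](O)[C@@]1(C)[C@@]1(O)[C@@H]([Hg]OC(=O)C(F)(F)F)C[C@](C)(Cl)[C@@H](Br)C1
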